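X at 12 h follows, in my reckoning, from how many lifetimes of G fit into the reading time.

common to all: G 13 mM

| run | Q | remark | time |
|---|---|---|---|
| gamma | 2.8 mM | run made earlier |  |
| beta | 39 mM | run made earlier |  |
| north-east | 4.00 mM |  | 12 h |
| north | 11.7 mM |  | 12 h |
| north-west | 50.0 mM |  | 12 h |
| south-east | 20.0 mM |  | 12 h |
| east | 6.00 mM |  | 12 h |
| south-west | 25.0 mM |  | 12 h |

| run | time / h | X / % | G / % |
|---|---|---|---|
| gamma | 0.833 | 1.9 | 98.1 |
| gamma | 2.00 | 3.0 | 101.9 |
| gamma | 4.00 | 2.3 | 97.1 |
| gamma | 6.00 | 2.4 | 95.5 |
| beta | 0.500 | 3.1 | 97.1 |
| beta | 1.00 | 6.8 | 93.5 |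
| beta | 2.50 | 17.2 | 83.9 |
| beta | 6.00 | 29.6 | 70.1 |

(scatter of a reading: 1 percentage point)

- ranking by amount of X, in percent of the G charged, from high to low, at 12 h (north-east / north / north-west / south-east / east / south-west)
- the amount of X, in percent of the G charged of the flask you put first, at 12 h
- the amount of X, in percent of the G charged of the flask you put last, at 12 h

**Main step.** I take G + Q to X by itself, with Q held at its charge, the pseudo-first-order picture. In beta, G falls to 83.9 % by 2.50 h, which reads as a rate constant of 1.80 /M/h. In north-west, with 50.0 mM of Q, that puts 1.08 lifetimes of G into 12 h. I call this the lifetime count, the rate constant times the Q charged times the time. A count so reckoned gives X as one minus e to the minus count, here 66.0 %.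

**Adding the fade.** Beta slows between its windows: the later lifetimes per hour are 0.731 of the early ones, a reading with scatter. Yet X has taken 9.87 % of beta's Q by 6.00 h, so that use of Q does not account for the slowing. I treat it as a decay with time constant 9.58 h, and as my own assumption I carry that over to north-west. The count drops to 0.616, and X to 46.0 %.

**The rest.** G and X in beta still sum to 99.7 % at 6.00 h, so I add no further loss. Gamma's X, 2.4 %, is too small against the scatter of 1 percentage point to show a fade, so north-east keeps its plain count of 0.0864, or 8.28 %.

**The forecast.** It ranks north-west > south-west > south-east > north > east > north-east, with 52 % on top (range 42 % to 65 %) and 5 % last (range 3 % to 8 %): “X should rise steadily with Q, so the ranking follows Q”. My figures differ from both of its numbers.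

**The flask.** The flask ranks north-west > south-west > south-east > north > east > north-east, the same order as the forecast, with north-west at 43.0 % and north-east at 7.46 %. North-west keeps 24.8 % of its own Q charge at 12.0 h. Its remaining G, 49.4 %, equals a count of 0.705, against my faded 0.616 and plain 1.08.

    G + Q → X (k = 2.31 /M/h)
    Q + X → E (k = 0.0372 /M/h)
    G + X → J (k = 1.29 /M/h)
    2 Q → D (k = 2.06 /M/h)

**Second flask.** With 10 mM of Q in place of north-east's charge, the plain count is 0.216, which gives 19.4 % converted. The flask keeps 81 % of its G and holds 16.1 % of X.

(The earlier runs and the new flask are calculated on assumed constants, and the scatter is random.)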